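**Assumptions (one line each):**
- Cadiolide A has no sp³ stereocentre, so the "single enantiomer" requirement is trivially met. The only stereo-element is the Z-exocyclic alkene, in which the ring O and the 4-hydroxyphenyl group are cis (O/C(=C\Ar) in the SMILES).
- (3,5-Dibromo-4-methoxyphenyl)boronic acid is taken as commercially available, or as its pinacol ester.
- All three phenols are carried as methyl ethers and removed together in the last step.

**Retrosynthesis**
- The last step is global O-demethylation of the trimethyl ether.
- The Z-arylidene comes from aldol/E1cB condensation of the acidic γ-CH2 of a 3-aroyl-4-arylbutenolide with anisaldehyde. The Z isomer is the thermodynamic product.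
- The C4 aryl group comes from Suzuki coupling of the enol triflate of a 3-aroyltetronic acid.
- The 3-aroyltetronic acid comes from C-acylation of tetronic acid with 3,5-dibromo-4-methoxybenzoic acid. The butenolide ring is already present in tetronic acid, so no ring has to be built.

**Route**

Step 1
Reactants: 1 (tetronic acid), 2 (3,5-dibromo-4-methoxybenzoic acid)
Product: 3 (3-(3,5-dibromo-4-methoxybenzoyl)-4-hydroxyfuran-2(5H)-one)
Conditions: EDC·HCl, DMAP (3 equiv), CH2Cl2, 0 °C → rt; then 1 M HCl work-up
Reagents that add atoms: none
Why: Steglich O-acylation of the tetronic acid enol is followed by DMAP-mediated O→C acyl migration. This gives the stable, strongly acidic 3-acyltetronic acid. No stereocentre is formed.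

Step 2
Reactants: 3, 4 (triflic anhydride)
Product: 5 (3-(3,5-dibromo-4-methoxybenzoyl)-4-(triflyloxy)furan-2(5H)-one)
Conditions: Tf2O, DIPEA, CH2Cl2, −78 → 0 °C; use crude or after a quick silica plug
Reagents that add atoms: Tf2O, O=S(=O)(OS(=O)(=O)C(F)(F)F)C(F)(F)F
Why: Enol triflation of the vinylogous acid gives the fully conjugated ring (endocyclic) enol triflate. I assume this is favoured over the cross-conjugated exocyclic triflate. It is a substituted-olefin enol triflate with no stereocentre.

Step 3
Reactants: 5, 6 ((3,5-dibromo-4-methoxyphenyl)boronic acid)
Product: 7 (3-(3,5-dibromo-4-methoxybenzoyl)-4-(3,5-dibromo-4-methoxyphenyl)furan-2(5H)-one)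
Conditions: Pd(PPh3)4 (5 mol%), K3PO4, dioxane/H2O (20:1), 40–50 °C
Reagents that add atoms: none (the aryl group comes from reactant 6)
Why: Suzuki–Miyaura coupling. The β-acyl enol triflate is far more reactive toward Pd(0) than the hindered aryl bromides, so it should couple selectively at mild temperature. No stereocentre is formed.

Step 4
Reactants: 7, 8 (4-methoxybenzaldehyde)
Product: 9 (trimethyl ether of cadiolide A, Z)
Conditions: 8 (1.5 equiv), DBU, THF, 0 °C; then MsCl, Et3N, 0 °C → rt
Reagents that add atoms: none (MsCl leaves as MsOH)
Why: Vinylogous aldol condensation. The C5-H2 is acidic (γ-position of a 3-acylbutenolide), the aldolate is mesylated, and E1cB elimination gives the arylidene. The Z alkene is thermodynamically preferred, with the aryl group syn to the small ring O and anti to the C4 aryl ring.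

Step 5
Reactants: 9
Product: 10 (cadiolide A)
Conditions: BBr3 (9 equiv), CH2Cl2, −78 → 0 °C; aqueous NaHCO3/NH4Cl quench
Reagents that add atoms: none
Why: BBr3 cleaves aryl methyl ethers, including the hindered 2,6-dibromoanisoles, under non-reducing conditions, so the C–Br bonds survive. The enol lactone and Z-olefin are retained at low temperature.

**Checks**
- **Structure:** The product has a butenolide ring with C3-aroyl, C4-aryl and C5=CH-C6H4OH, matching the target. Both dibromo-hydroxyphenyl groups sit on C3 (as the aroyl) and C4, and the unbrominated hydroxyphenyl is on the arylidene. The formula is C24H12Br4O6, and Z is set in step 4.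
- **Atom balance:** Step 1 is acid + tetronic acid − H2O. Step 2 releases TfOH. Step 3 is a Suzuki coupling. Step 4 is aldol condensation − H2O. Step 5 converts three OMe to OH.
- **Functional-group survival:** The aryl bromides are intact through steps 1–5, and the lactone and ketone are untouched.
- **Stereochemistry:** There are no sp³ centres, and the Z-olefin is set in step 4 and not touched in step 5.

**Compound list**

| # | Name | SMILES | Role |
|---|---|---|---|
| 1 | Tetronic acid (4-hydroxyfuran-2(5H)-one) | OC1=CC(=O)OC1 | starting material |
| 2 | 3,5-Dibromo-4-methoxybenzoic acid | COc1c(Br)cc(cc1Br)C(=O)O | starting material |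
| 3 | 3-(3,5-Dibromo-4-methoxybenzoyl)tetronic acid | COc1c(Br)cc(cc1Br)C(=O)C1=C(O)COC1=O | intermediate |
| 4 | Triflic anhydride | O=S(=O)(OS(=O)(=O)C(F)(F)F)C(F)(F)F | starting material (reagent) |
| 5 | 3-Aroyl-4-triflyloxy-furan-2(5H)-one | COc1c(Br)cc(cc1Br)C(=O)C1=C(OS(=O)(=O)C(F)(F)F)COC1=O | intermediate |
| 6 | (3,5-Dibromo-4-methoxyphenyl)boronic acid | COc1c(Br)cc(B(O)O)cc1Br | starting material |
| 7 | 3-Aroyl-4-aryl-furan-2(5H)-one (bis-OMe) | COc1c(Br)cc(cc1Br)C(=O)C1=C(c2cc(Br)c(OC)c(Br)c2)COC1=O | intermediate |
| 8 | 4-Methoxybenzaldehyde | COc1ccc(C=O)cc1 | starting material |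
| 9 | Cadiolide A trimethyl ether (Z) | O=C1O/C(=C\c2ccc(OC)cc2)C(c2cc(Br)c(OC)c(Br)c2)=C1C(=O)c1cc(Br)c(OC)c(Br)c1 | intermediate |
| 10 | Cadiolide A | O=C1O/C(=C\c2ccc(O)cc2)C(c2cc(Br)c(O)c(Br)c2)=C1C(=O)c1cc(Br)c(O)c(Br)c1 | target |

**Totals:** 5 steps in total and 5 steps in the longest linear sequence.

**Three steps most likely to fail**
1. **Step 2, regioselective triflation.** Triflation of the 3-acyltetronate could occur on the aroyl oxygen and give the exocyclic enol triflate, which would then couple at the wrong carbon.
   - Fallback: start from 3,4-dibromofuran-2(5H)-one instead. Do a C4-selective Suzuki coupling, then the arylidene condensation, then install the C3 aroyl by carbonylative Suzuki coupling (ArB(OH)2, CO) before the final demethylation.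
2. **Step 3, Suzuki coupling.** The dibromoaryl boronic acid is an AB2-type monomer and could oligomerize or protodeboronate, and the triflate could hydrolyse.
   - Fallback: couple 4-methoxyphenylboronic acid instead, demethylate, tetrabrominate the two activated phenols with Br2, and only then run the arylidene condensation with a protected p-hydroxybenzaldehyde.
3. **Step 4, arylidene condensation.** DBU could add to the electrophilic core, the aldolate could undergo retro-aldol, or Z/E selectivity could be poor.
   - Fallback: convert 7 to its 2-silyloxyfuran (TBSOTf, Et3N) and run a vinylogous Mukaiyama aldol with 8 (BF3·OEt2), then dehydrate with MsCl/Et3N or DBU.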